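## Structural features

The target 16 is an achiral benzophenone in which ring A (C1–C6), a fully substituted benzene, is joined through the ketone carbon C7 to ring B, a 3-hydroxyphenyl group. Ring A carries C7 at C1, free hydroxyls at C2 and C6, a methoxy group at C4 and 3-methylbut-2-enyl (prenyl) chains at C3 and C5, so it has a local mirror plane through C1 and C4. There is no stereocentre, and both olefins end in geminal methyl groups, so no configuration has to be set. The fragile parts are the two prenyl groups, each ortho to a free phenol (acid closes them to 2,2-dimethylchromans, hydrogenation saturates them, oxidants attack them), and ring A itself, which is very electron-rich and ambident under base. The real difficulty is regiochemical bookkeeping on a hexasubstituted ring: the aroyl group must sit between two oxygens, the C4 oxygen must end as a methyl ether while the C2 and C6 oxygens end free, the prenyl groups must go onto carbon and not oxygen, and the ring B phenol must be released without touching the prenyl groups. The key step uses the fact that C1, which bears C7, has a hydroxyl on its neighbour C2 and an oxygen on C6: an ortho-hydroxyaryl ketone of this kind results when an aryne (C1≡C2) takes up the acyl group and the hydroxyl oxygen of a benzoic acid on adjacent carbons, and the C6 oxygen next to the aryne bond decides the orientation.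

## Logic of the disconnections

16 to 15. The ring B O–H is traced back to an O–CH2 bond of an allyl ether. The ring B phenol is the one nucleophile outside ring A that would compete in the prenylation, so it must stay masked until the end. The mask must then come off without acid, hydrogenolysis or strong Lewis acid, which excludes a benzyl ether at this stage. The forward step therefore needs a neutral allyl transfer that leaves trisubstituted olefins alone.

15 to 12 and 13 through 14. The two aryl–CH2 bonds at C3 and C5 are cut, one after the other, with the monoalkylated 14 lying between. These are the only unsubstituted positions of ring A in 12, and each is ortho to one hydroxyl, para to the other and ortho to the methoxy group, so no positional control is needed. Ten carbons are removed and a symmetric core remains. The forward step consumes two equivalents of 13, must favour alkylation at carbon over oxygen, and must stop after two alkylations.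

12 to 11. The C6 hydroxyl is traced back to a methyl ether (the O–CH3 bond is restored). Both ether oxygens of ring A are then methyl ethers, so ring A can come from a symmetric precursor. The C6 methoxy differs from the C4 methoxy only by lying next to the carbonyl, so the forward step must be a chelation-controlled cleavage. It must also spare the allyl ether, which rules out BCl3 and BBr3, reagents that rearrange aryl allyl ethers.

11 to 8 and 9 through 10. The C1–C7 and C2–O bonds are cut together. This separates the two rings, removes the only ketone, and reduces ring A to an aryne whose substituents already encode the oxygen pattern. The forward step must add the carboxylate oxygen of 9 to the aryne carbon remote from the flanking methoxy group and then move the acyl group to the adjacent carbon before the aryl anion is protonated. Compound 9 carries the ring B oxygen as an allyl ether rather than a benzyl ether for the reasons stated under the first two cuts.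

8 to 6 through 7. The O–S bond of the triflate is cut and the phenol oxygen is traced back to a carbamate. The carbamate is the group that directs the silicon into place, and its removal and the triflation can share one flask. The forward step must avoid handling the free ortho-silyl phenol 7, which is prone to protodesilylation.

6 to 2 through 3, 4 and 5. The C2–Si bond is cut. A directed ortho-metalation places silicon on the carbon between the carbamate and a methoxy group, which is exactly the carbon that will carry C7. The forward step must metalate next to the carbamate and not between the two methoxy groups, and must trap the aryllithium before the acyl group migrates.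

2 to 1. The carbamate C–O bond is cut, leading to the symmetric, purchasable phenol 1. The only demand is clean O-carbamoylation.

## Other disconnections considered

Alternative 1: The cut runs through ring A itself: bonds C3–C4, C4–C5 and C1–C2 (target numbering) are broken, so that ring A is assembled from cyclobutenone A2 and siloxyalkyne A3.

- Forward key step: on heating, A2 would open to a vinylketene, add across A3 in a (2+2) sense, reopen to a dienylketene and close by 6π electrocyclisation to phenol A1.
- In its favour: both prenyl groups are on carbon before the ring exists, so the C- versus O-alkylation problem of step 6 does not arise, and here it is the better plan. The single free hydroxyl of A1 is the future C4 oxygen, so its methylation would be unambiguous; on this point it is at least the equal of the chelation-controlled demethylation of step 5.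
- Against it here: ring B and C7 still have to be attached at the one remaining ring CH of A1, which is flanked by two bulky ethers, under conditions that two prenyl groups tolerate. The ethyl ether would then have to be cleaved with both prenyl groups present, whereas the chosen plan does the corresponding ether cleavage before any prenyl group exists.
- Mechanism: the pericyclic cascade takes its regiochemistry from the polarisation of the ynol ether, the aryne insertion from the flanking methoxy group; both are dependable.
- Step economy: A2 and A3 each need several steps from catalogue materials, and benzannulation, methylation, acylation and two deprotections follow. That is roughly a dozen operations against seven.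

Alternative 2: The cut is made inside each prenyl chain, at the CH2–CH bond, with both benzylic carbons already on C3 and C5 as ammoniomethyl groups.

- Forward key step: bis-ammonium salt A5, treated with excess Grignard reagent A6 and catalytic CuI, would form two ortho-quinone methides in turn, each taking the alkenyl group at its exocyclic carbon, to give A4, the ring B silyl ether of the target.
- In its favour: aminomethylation is specific for carbon and a quinone methide accepts the nucleophile only at its exocyclic carbon, so neither O-alkylation nor a rearranged (reverse) prenyl group can arise. On the selectivity of prenyl installation it is the better of the two plans, and it acts on the same symmetric diphenol stage as the chosen plan (the stage of 12).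
- Against it here: it does not address how the hexasubstituted benzophenone core is made, so the C1–C7 bond still needs an acylation or the aryne insertion. Excess A6 meets the diaryl ketone of A5, which is shielded only by its flanking phenoxides. The silyl ether on ring B would not survive fluoride-triggered aryne formation, so the protecting group would have to be changed on the way.
- Mechanism: conjugate addition to a transient quinone methide against alkylation of an ambident phenoxide.
- Step economy: aminomethylation, quaternisation, alkenylation and desilylation replace one alkylation and one deallylation, about two operations more. Its tactic is kept as the fallback for step 6.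

Alternative 3: The cut goes through ring A at C2–C3 and C5–C6, leaving a three-carbon diacyl unit and a symmetric ketone that already carries both prenyl chains.

- Forward key step: enol ether A8, made from ketone A9, would be acylated at both α-carbons by malonyl dichloride A10 and would aromatise to triol A7.
- In its favour: it is the shortest conceivable route to a ring A with both prenyl groups and all three oxygens in place, from cheap symmetric materials. On operations needed to reach a diprenylated ring A it is the better plan, and in overall count it is roughly the equal of the chosen plan if every step behaved.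
- Against it here: A7 is a triol, so the methyl group that A8 carried on the future C4 oxygen is lost. It must be put back selectively on the most hindered hydroxyl, which is realistic only after acylation has tied up the other two by chelation. A10 releases strong acid next to two acid-sensitive olefins. Acylation on oxygen and closure to a pyranone is a known competing course for such bis-acid chlorides. Ring B must then be attached by a Friedel–Crafts-type acylation of A7, where chroman formation threatens.
- Comparison: structurally it fixes the prenyl positions by construction (better) but leaves the C1–C7 bond and the oxygen differentiation unsolved (worse). The chosen plan gets both from one aryne step. Mechanistically it is a twofold C-acylation with enolisation against a polar aryne insertion.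

Key step: step 4

Assumption: 9 is treated as a purchasable benzoic acid; its allyl ether takes no part in the aryne insertion.

## Route

Step 1
Reactants: 1 3,5-dimethoxyphenol
Product: 2 3,5-dimethoxyphenyl N-(propan-2-yl)carbamate
Conditions: i-PrNCO (1.5 equiv), Et3N (0.2 equiv), CH2Cl2, rt
Reagents that add atoms: isopropyl isocyanate, CC(C)N=C=O
Why: Amine-catalysed addition of the phenol to the isocyanate (O-carbamoylation); the secondary carbamate is chosen because it can later be removed by a mild E1cB elimination.

Step 2
Reactants: 2 3,5-dimethoxyphenyl N-(propan-2-yl)carbamate
Product: 6 3,5-dimethoxy-2-(trimethylsilyl)phenyl N-(propan-2-yl)carbamate, via N-silyl carbamate 3 (not isolated), via C2-lithiated N-silyl carbamate 4 (not isolated), via N-silyl C2-silyl carbamate 5 (not isolated)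
Conditions: TBSOTf (1.1 equiv), TMEDA (1.1 equiv), Et2O, 0 °C to rt; then TMEDA (2 equiv), n-BuLi (2 equiv), −78 °C; TMSCl (3.5 equiv), −78 °C to rt; aq NaHSO4
Reagents that add atoms: chlorotrimethylsilane, C[Si](C)(C)Cl; tert-butyldimethylsilyl trifluoromethanesulfonate, CC(C)(C)[Si](C)(C)OS(=O)(=O)C(F)(F)F (its silyl group is carried only by 3, 4 and 5 and is lost on work-up); n-butyllithium, [Li]CCCC (its lithium is carried only by 4)
Why: In situ N-silylation turns the N–H carbamate into a tertiary carbamate, the strongest directing group on the ring, so directed ortho-metalation should occur at C2 (equivalent to C6), between the carbamate and a methoxy group, in preference to C4 between two methoxy groups. TMSCl traps the aryllithium at −78 °C before an anionic ortho-Fries shift can begin, and the N–Si bond is hydrolysed on acidic work-up.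

Step 3
Reactants: 6 3,5-dimethoxy-2-(trimethylsilyl)phenyl N-(propan-2-yl)carbamate
Product: 8 3,5-dimethoxy-2-(trimethylsilyl)phenyl trifluoromethanesulfonate, via 3,5-dimethoxy-2-(trimethylsilyl)phenol 7 (not isolated)
Conditions: DBU (1.5 equiv), Et2NH (1.2 equiv), MeCN, 40 °C; then PhNTf2 (1.5 equiv), rt
Reagents that add atoms: N-phenylbis(trifluoromethanesulfonimide), O=S(=O)(N(c1ccccc1)S(=O)(=O)C(F)(F)F)C(F)(F)F
Why: DBU deprotonates the N–H carbamate, which expels the phenoxide and isopropyl isocyanate (E1cB carbamate cleavage), and diethylamine captures the isocyanate as a urea. The phenoxide of 7 is O-sulfonylated by PhNTf2 in the same flask, so the protodesilylation-prone ortho-silyl phenol is never handled.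

Step 4
Reactants: 8 3,5-dimethoxy-2-(trimethylsilyl)phenyl trifluoromethanesulfonate; 9 3-(prop-2-enyloxy)benzoic acid
Product: 11 [3-(prop-2-enyloxy)phenyl](2-hydroxy-4,6-dimethoxyphenyl)methanone, via 3,5-dimethoxybenzyne 10 (not isolated)
Conditions: 8 (1.3 equiv), CsF (4 equiv), THF, 125 °C, sealed tube
Reagents that add atoms: none
Why: Fluoride attacks the silicon of 8 and the neighbouring triflate departs, releasing aryne 10 slowly so that its stationary concentration stays low. The caesium carboxylate of 9 adds through oxygen to the aryne carbon remote from the adjacent methoxy group (the carbon that carried the triflate), because the inductively withdrawing C–O bond stabilises the aryl anion developing on the carbon next to it and the distorted aryne is most electrophilic at the far carbon. That aryl anion lies ortho to the new aryl ester and attacks its carbonyl in a 4-exo-trig sense; the strained four-membered hemiketal alkoxide is only a transient and opens by C–O cleavage to the chelated caesium 2-acylphenoxide, so the C2–O and C1–C7 bonds form in one operation and no ring of the product is closed. The closest known reaction type is the fluoride-induced σ-insertion of arynes into the C–O bond of carboxylic acids to give ortho-hydroxyaryl ketones, an intramolecular anionic O-to-C acyl shift related to the anionic ortho-Fries rearrangement and to aryne acyl-alkylation. No stereocentre is created. Two selectivities are needed: the regiochemistry that places the acyl group between two oxygens is secured by the methoxy group flanking the aryne bond, and acyl migration is favoured over protonation of the aryl anion (which would stop at a simple aryl ester) by the aprotic medium, the high temperature and the excess CsF that holds the acid proton as bifluoride. The allyl ether of 9 has no acidic or nucleophilic site, is well below the temperature of a Claisen rearrangement, and its olefin should not compete with the carboxylate for 10.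

Step 5
Reactants: 11 [3-(prop-2-enyloxy)phenyl](2-hydroxy-4,6-dimethoxyphenyl)methanone
Product: 12 [3-(prop-2-enyloxy)phenyl](2,6-dihydroxy-4-methoxyphenyl)methanone
Conditions: MgI2·OEt2 (3 equiv), toluene/THF, 80 °C; then 1 M HCl
Reagents that add atoms: none
Why: Chelation-controlled nucleophilic demethylation: magnesium bridges the carbonyl oxygen and the C6 methoxy oxygen, and iodide removes the activated methyl group by SN2. The C4 methoxy group and the ring B allyl ether cannot chelate and should stay, which is why this reagent is preferred to BCl3, known to trigger charge-accelerated Claisen rearrangement of aryl allyl ethers.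

Step 6
Reactants: 12 [3-(prop-2-enyloxy)phenyl](2,6-dihydroxy-4-methoxyphenyl)methanone; 13 1-bromo-3-methylbut-2-ene (prenyl bromide)
Product: 15 [2,6-dihydroxy-4-methoxy-3,5-bis(3-methylbut-2-enyl)phenyl][3-(prop-2-enyloxy)phenyl]methanone, via C3-monoprenyl ketone 14 (not isolated)
Conditions: 13 (2.2 equiv in all, in portions), 10% aq KOH (3 equiv), 0 °C to rt
Reagents that add atoms: 1-bromo-3-methylbut-2-ene (the second equivalent of 13), CC(C)=CCBr
Why: Twofold C-alkylation of an ambident phenoxide, the classical C-prenylation of acylphloroglucinol-type phenols: in water the oxygen termini are hydrogen-bonded, so the soft allylic bromide is taken at carbon, first at C3 to give 14 and then, by a second equivalent of 13, at C5 of the still ionised 14. C3 and C5 are the only free ring A positions, each ortho and para to a phenoxide oxygen, so the two alkylations need no positional control. Ring B has no ionisable group, and limiting 13 to about two equivalents restrains a third alkylation.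

Step 7
Reactants: 15 [2,6-dihydroxy-4-methoxy-3,5-bis(3-methylbut-2-enyl)phenyl][3-(prop-2-enyloxy)phenyl]methanone
Product: 16 [2,6-dihydroxy-4-methoxy-3,5-bis(3-methylbut-2-enyl)phenyl](3-hydroxyphenyl)methanone
Conditions: Pd(PPh3)4 (5 mol %), morpholine (5 equiv), THF, rt
Reagents that add atoms: none
Why: Tsuji–Trost-type deallylation: zerovalent palladium ionises the aryl allyl ether to a π-allyl complex and the ring B phenoxide, and morpholine takes the allyl group. The prenyl groups carry no leaving group and the neutral medium avoids chroman formation.

## Compound list

1 | 3,5-dimethoxyphenol | COc1cc(O)cc(OC)c1 | starting material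
2 | 3,5-dimethoxyphenyl N-(propan-2-yl)carbamate | COc1cc(OC)cc(OC(=O)NC(C)C)c1 | intermediate
3 | 3,5-dimethoxyphenyl N-(tert-butyldimethylsilyl)-N-(propan-2-yl)carbamate | COc1cc(OC)cc(OC(=O)N(C(C)C)[Si](C)(C)C(C)(C)C)c1 | intermediate (not isolated)
4 | [2-{[(tert-butyldimethylsilyl)(propan-2-yl)carbamoyl]oxy}-4,6-dimethoxyphenyl]lithium | [Li]c1c(OC)cc(OC)cc1OC(=O)N(C(C)C)[Si](C)(C)C(C)(C)C | intermediate (not isolated)
5 | 3,5-dimethoxy-2-(trimethylsilyl)phenyl N-(tert-butyldimethylsilyl)-N-(propan-2-yl)carbamate | COc1cc(OC)c([Si](C)(C)C)c(OC(=O)N(C(C)C)[Si](C)(C)C(C)(C)C)c1 | intermediate (not isolated)
6 | 3,5-dimethoxy-2-(trimethylsilyl)phenyl N-(propan-2-yl)carbamate | COc1cc(OC)c([Si](C)(C)C)c(OC(=O)NC(C)C)c1 | intermediate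
7 | 3,5-dimethoxy-2-(trimethylsilyl)phenol | COc1cc(O)c([Si](C)(C)C)c(OC)c1 | intermediate (not isolated)
8 | 3,5-dimethoxy-2-(trimethylsilyl)phenyl trifluoromethanesulfonate | COc1cc(OC)c([Si](C)(C)C)c(OS(=O)(=O)C(F)(F)F)c1 | intermediate
9 | 3-(prop-2-enyloxy)benzoic acid | C=CCOc1cccc(C(=O)O)c1 | starting material
10 | 3,5-dimethoxybenzyne (1,2-didehydro-3,5-dimethoxybenzene) | COC1=CC(OC)=CC#C1 | intermediate (not isolated)
11 | [3-(prop-2-enyloxy)phenyl](2-hydroxy-4,6-dimethoxyphenyl)methanone | COc1cc(O)c(C(=O)c2cccc(OCC=C)c2)c(OC)c1 | intermediate
12 | [3-(prop-2-enyloxy)phenyl](2,6-dihydroxy-4-methoxyphenyl)methanone | COc1cc(O)c(C(=O)c2cccc(OCC=C)c2)c(O)c1 | intermediate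
13 | 1-bromo-3-methylbut-2-ene (prenyl bromide) | CC(C)=CCBr | starting material
14 | [2,6-dihydroxy-4-methoxy-3-(3-methylbut-2-enyl)phenyl][3-(prop-2-enyloxy)phenyl]methanone | COc1cc(O)c(C(=O)c2cccc(OCC=C)c2)c(O)c1CC=C(C)C | intermediate (not isolated)
15 | [2,6-dihydroxy-4-methoxy-3,5-bis(3-methylbut-2-enyl)phenyl][3-(prop-2-enyloxy)phenyl]methanone | COc1c(CC=C(C)C)c(O)c(C(=O)c2cccc(OCC=C)c2)c(O)c1CC=C(C)C | intermediate
16 | [2,6-dihydroxy-4-methoxy-3,5-bis(3-methylbut-2-enyl)phenyl](3-hydroxyphenyl)methanone | COc1c(CC=C(C)C)c(O)c(C(=O)c2cccc(O)c2)c(O)c1CC=C(C)C | target

## Step count and least certain steps

Total: 7 steps. Longest linear sequence: 7 steps (1 to 16); 9 enters at step 4 and 13 at step 6.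

Step 4 (key step). The aryl anion may be protonated before the acyl group migrates, which stops the sequence at simple O-arylation. Regioselectivity of carboxylate addition may erode at 125 °C, and the product phenoxide may be arylated by surplus aryne. Fallback: abandon the aryne for an electrophilic acylation of a symmetric arene. Acid 9 is activated with trifluoroacetic anhydride in CH2Cl2 to 3-(prop-2-enyloxy)benzoic trifluoroacetic anhydride F1. F1 acylates purchasable 1,3,5-trimethoxybenzene (Friedel–Crafts acylation without a metal Lewis acid, single product by symmetry) to give [3-(prop-2-enyloxy)phenyl](2,4,6-trimethoxyphenyl)methanone F2. Excess MgI2·OEt2 under the conditions of step 5 then cleaves both carbonyl-flanking methyl ethers. This fallback sets out from 9 and returns to the route at 12.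

Step 6. Alkylation at oxygen may compete with alkylation at carbon, the second alkylation may lag behind the first so that the reaction stalls at the monoalkylated stage, and a third alkylation at an already substituted ring carbon would destroy the aromatic ring. Fallback: build each chain through an ortho-quinone methide. Compound 12 is aminomethylated at C3 and C5 (aqueous formaldehyde, dimethylamine, EtOH; Mannich reaction) to [3-(prop-2-enyloxy)phenyl]{3,5-bis[(dimethylamino)methyl]-2,6-dihydroxy-4-methoxyphenyl}methanone F3. Quaternisation with iodomethane gives the bis(trimethylammonium) diiodide F4. Excess 2-methylprop-1-enylmagnesium bromide with catalytic CuI in THF (−78 to 0 °C) then deprotonates the phenols, expels trimethylamine and adds the alkenyl group to each exocyclic carbon. This fallback sets out from 12 and returns at 15.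

Step 5. The allyl ether may be lost by iodide attack under Lewis-acid activation. The demethylation may also stall because the C2 oxygen already occupies the carbonyl as a magnesium chelate. Fallback: change the protecting-group plan so that a boron halide can be used. Compound 8 is combined with purchasable 3-(benzyloxy)benzoic acid under the conditions of step 4 to give [3-(benzyloxy)phenyl](2-hydroxy-4,6-dimethoxyphenyl)methanone F5. BCl3 with pentamethylbenzene in CH2Cl2 (−78 to 0 °C) removes the chelated methyl group and the benzyl group together, giving (2,6-dihydroxy-4-methoxyphenyl)(3-hydroxyphenyl)methanone F6. F6 is prenylated directly with 13 in aqueous KOH as in step 6. This fallback sets out from 8 and returns at 16. It saves the deallylation but accepts that the ring B phenoxide competes for 13.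

Step 2. Metalation may occur between the two methoxy groups instead of next to the carbamate, or the carbamoyl group may migrate to carbon before silylation. Fallback: fix the position with a halogen and move silicon from oxygen to carbon. Phenol 1 is brominated with N-bromosuccinimide in CH2Cl2 at −78 °C, where the less hindered position ortho to the hydroxyl should be preferred, to give 2-bromo-3,5-dimethoxyphenol F7. Hexamethyldisilazane converts F7 into (2-bromo-3,5-dimethoxyphenoxy)trimethylsilane F8. n-BuLi in THF at −100 °C effects bromine–lithium exchange and a retro-Brook O-to-C silyl shift to the lithium salt of 7, which is quenched with trifluoromethanesulfonic anhydride. This fallback sets out from 1 and returns at 8.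

## Further compounds

F1 | step 4 | 3-(prop-2-enyloxy)benzoic trifluoroacetic anhydride | C=CCOc1cccc(C(=O)OC(=O)C(F)(F)F)c1
F2 | step 4 | [3-(prop-2-enyloxy)phenyl](2,4,6-trimethoxyphenyl)methanone | COc1cc(OC)c(C(=O)c2cccc(OCC=C)c2)c(OC)c1
F3 | step 6 | [3-(prop-2-enyloxy)phenyl]{3,5-bis[(dimethylamino)methyl]-2,6-dihydroxy-4-methoxyphenyl}methanone | COc1c(CN(C)C)c(O)c(C(=O)c2cccc(OCC=C)c2)c(O)c1CN(C)C
F4 | step 6 | {2,4-dihydroxy-6-methoxy-3-[3-(prop-2-enyloxy)benzoyl]-1,5-phenylene}bis(N,N,N-trimethylmethanaminium) diiodide | COc1c(C[N+](C)(C)C)c(O)c(C(=O)c2cccc(OCC=C)c2)c(O)c1C[N+](C)(C)C.[I-].[I-]
F5 | step 5 | [3-(benzyloxy)phenyl](2-hydroxy-4,6-dimethoxyphenyl)methanone | COc1cc(O)c(C(=O)c2cccc(OCc3ccccc3)c2)c(OC)c1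
F6 | step 5 | (2,6-dihydroxy-4-methoxyphenyl)(3-hydroxyphenyl)methanone | COc1cc(O)c(C(=O)c2cccc(O)c2)c(O)c1
F7 | step 2 | 2-bromo-3,5-dimethoxyphenol | COc1cc(O)c(Br)c(OC)c1
F8 | step 2 | (2-bromo-3,5-dimethoxyphenoxy)trimethylsilane | COc1cc(O[Si](C)(C)C)c(Br)c(OC)c1
A1 | alternative 1 | 3-ethoxy-2,6-bis(3-methylbut-2-enyl)-5-(triisopropylsilyloxy)phenol | CCOc1cc(O[Si](C(C)C)(C(C)C)C(C)C)c(CC=C(C)C)c(O)c1CC=C(C)C
A2 | alternative 1 | 3-ethoxy-4-(3-methylbut-2-enyl)cyclobut-2-en-1-one | CCOC1=CC(=O)C1CC=C(C)C
A3 | alternative 1 | triisopropyl[(5-methylhex-4-en-1-yn-1-yl)oxy]silane | CC(C)=CCC#CO[Si](C(C)C)(C(C)C)C(C)C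
A4 | alternative 2 | [3-(tert-butyldimethylsilyloxy)phenyl][2,6-dihydroxy-4-methoxy-3,5-bis(3-methylbut-2-enyl)phenyl]methanone | COc1c(CC=C(C)C)c(O)c(C(=O)c2cccc(O[Si](C)(C)C(C)(C)C)c2)c(O)c1CC=C(C)C
A5 | alternative 2 | {5-[3-(tert-butyldimethylsilyloxy)benzoyl]-4,6-dihydroxy-2-methoxy-1,3-phenylene}bis(N,N,N-trimethylmethanaminium) diiodide | COc1c(C[N+](C)(C)C)c(O)c(C(=O)c2cccc(O[Si](C)(C)C(C)(C)C)c2)c(O)c1C[N+](C)(C)C.[I-].[I-]
A6 | alternative 2 | 2-methylprop-1-enylmagnesium bromide | CC(C)=C[Mg]Br
A7 | alternative 3 | 2,4-bis(3-methylbut-2-enyl)benzene-1,3,5-triol | Oc1cc(O)c(CC=C(C)C)c(O)c1CC=C(C)C
A8 | alternative 3 | 6-methoxy-2,10-dimethylundeca-2,5,9-triene | COC(=CCC=C(C)C)CCC=C(C)C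
A9 | alternative 3 | 2,10-dimethylundeca-2,9-dien-6-one | CC(C)=CCCC(=O)CCC=C(C)C
A10 | alternative 3 | malonyl dichloride | O=C(Cl)CC(=O)Cl
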